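The symmetric hexamer is cut at the B–C and D–E methylene bridges into a central C–CH2–D bis-phloroglucinol and two A–B dimers of norflavaspidic type. Rings C and D are built, not bought: in each, the ring carbon carrying the central CH2 lies between two C–OH carbons, the imprint of a 2-substituted malonate. A twofold Claisen annulation of tetraethyl propane-1,1,3,3-tetracarboxylate with two molecules of tert-butyl 3,5-dioxooctanoate (C2 and C4 as nucleophiles, C3 as the third C–OH carbon) closes both rings and sets both butyryl groups in one operation; the tert-butyl esters mark the carbons later bridged to rings B and E.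

Key step: step 3

Remark: the target has no stereocentre, and its triketone and phenol rings are written in one of several equivalent tautomeric forms; all compounds are given as neutral species after work-up.

Step 1
Reactants: 1 diethyl malonate (2 equiv); 2 formaldehyde
Product: 4 tetraethyl propane-1,1,3,3-tetracarboxylate, via diethyl methylidenemalonate 3 (not isolated)
Conditions: 37% aq. CH2O (0.5 equiv), Et2NH (cat.), 5 °C → rt, then 100 °C
Reagents that add atoms: none
Why: Amine-catalysed Knoevenagel condensation should give the methylidenemalonate, which a second malonate captures at once by Michael addition, the standard way to this tetraester.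

Step 2
Reactants: 5 tert-butyl acetoacetate; 6 methyl butyrate
Product: 7 tert-butyl 3,5-dioxooctanoate
Conditions: LiN(iPr)2 (2.1 equiv per 5), THF, −78 → 0 °C; then 6 (0.5 equiv per 5), 0 °C → rt; then aq. HCl
Reagents that add atoms: none
Why: Claisen-type γ-acylation of the acetoacetate dianion, whose terminal carbanion attacks the ester while the excess dianion takes up the proton of the more acidic product; the tert-butyl ester is chosen because it resists lactonisation to the pyranone and is later removed by acid.

Step 3
Reactants: 4 tetraethyl propane-1,1,3,3-tetracarboxylate; 7 tert-butyl 3,5-dioxooctanoate (2.3 equiv)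
Product: 8 di-tert-butyl 3,3'-methylenebis(5-butanoyl-2,4,6-trihydroxybenzoate)
Conditions: NaOEt (8 equiv), EtOH/diglyme, 7 added slowly, 80 → 120 °C with distillation of EtOH; then cold 1 M HCl
Reagents that add atoms: none
Why: Proposed new method: under ethoxide only the doubly activated C2 and C4 of 7 are carbanion sites (C6 is not deprotonated), so one of them should acylate an ethyl ester carbon of one malonate terminus of 4 in a crossed Claisen condensation and the other then attack the second ester carbon of the same terminus, each ring losing two ethanol. The closest known reaction types are the sodium alkoxide condensation of diethyl malonate with diethyl 3-oxoglutarate to phloroglucinol dicarboxylates, the use of 2-alkylmalonates as twofold acyl donors in barbiturate syntheses, and the Claisen-mode cyclisation of 3,5,7-triketo esters to acylphloroglucinols; the twofold crossed case with a 2-substituted malonate and a 3,5-diketo ester has not been shown. Rings C and D each close by a 6-exo-trig attack of an enolate carbon on an ester carbonyl, and the resulting cyclohexane-1,3,5-trione tautomerises to the phloroglucinolate, which should make the sequence irreversible. No stereocentre is formed. The step needs C,C- over C,O-cyclisation, crossed over self-condensation and reaction at both termini: ethoxide reopens any pyranone or aryl lactone, the tert-butyl ester of 7 can neither serve as acyl donor nor lactonise, 7 is added slowly in slight excess over two equivalents, and removal of ethanol pulls the equilibria forward. The substitution pattern follows from connectivity alone, because the malonate carbon (central CH2), C2 (ester) and C4 (butyryl) must alternate with the three C–OH carbons.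

Step 4
Reactants: 8 di-tert-butyl 3,3'-methylenebis(5-butanoyl-2,4,6-trihydroxybenzoate)
Product: 10 bis(3-butanoyl-2,4,6-trihydroxyphenyl)methane, via diacid 9 (not isolated)
Conditions: TFA/CH2Cl2 (1:2), anisole, 0 °C → rt; evaporate; then dioxane/H2O, 80 °C
Reagents that add atoms: none
Why: Acidolysis of the tert-butyl esters (loss of 2-methylpropene) should give the 2,4,6-trihydroxybenzoic acids, which protodecarboxylate on gentle heating through ipso-protonation of the electron-rich ring, so that no base touches the methylene bridge and anisole intercepts tert-butyl cations.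

Step 5
Reactants: 10 bis(3-butanoyl-2,4,6-trihydroxyphenyl)methane
Product: 11 bis[3-butanoyl-5-(dimethylaminomethyl)-2,4,6-trihydroxyphenyl]methane
Conditions: CH2=NMe2 I (Eschenmoser's salt, 2.1 equiv), MeCN, 0 °C → rt; then aq. NaHCO3 to pH 7
Reagents that add atoms: N,N-dimethylmethyleneiminium iodide (Eschenmoser's salt), C=[N+](C)C.[I-]
Why: Mannich aminomethylation with a preformed iminium salt at the one free, doubly hydroxyl-flanked carbon of each ring, where only the bis-adduct can form because every other ring carbon is substituted.

Step 6
Reactants: 12 phloroglucinol; 13 butanoyl chloride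
Product: 14 1-(2,4,6-trihydroxyphenyl)butan-1-one (butyrylphloroglucinol)
Conditions: AlCl3 (3.5 equiv), PhNO2/CH2Cl2, 0 → 50 °C; then ice/HCl
Reagents that add atoms: none
Why: Friedel–Crafts C-acylation of phloroglucinol, in which the first acyl group deactivates the ring so that monoacylation should dominate.

Step 7
Reactants: 14 1-(2,4,6-trihydroxyphenyl)butan-1-one
Product: 15 2-butanoyl-3,5-dihydroxy-4,4-dimethylcyclohexa-2,5-dien-1-one (butyrylfilicinic acid)
Conditions: NaOMe (4 equiv), MeI (2.5 equiv), MeOH, 0 °C → rt; then aq. HCl
Reagents that add atoms: iodomethane, CI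
Why: Alkoxide-mediated dearomatising C-methylation of the phloroglucinolate, in which the second methyl group should enter mainly at the already methylated, more nucleophilic carbon to give the gem-dimethyl triketone, the classical access to acylfilicinic acids.

Step 8
Reactants: 15 butyrylfilicinic acid; 14 1-(2,4,6-trihydroxyphenyl)butan-1-one (3 equiv)
Product: 17 norflavaspidic acid (2-butanoyl-6-[(3-butanoyl-2,4,6-trihydroxyphenyl)methyl]-3,5-dihydroxy-4,4-dimethylcyclohexa-2,5-dien-1-one), via Mannich base 16 (not isolated)
Conditions: CH2=NMe2 I (Eschenmoser's salt, 1.0 equiv), MeCN, 0 °C; then 14, NaOAc, 60 °C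
Reagents that add atoms: N,N-dimethylmethyleneiminium iodide (Eschenmoser's salt), C=[N+](C)C.[I-]
Why: Mannich aminomethylation of the free C6 of the triketone followed by acetate-buffered loss of dimethylamine should give the 6-methylidene triketone, a quinone-methide-type acceptor that alkylates a free ring carbon of 14 by conjugate addition and rearomatisation, the excess of 14 limiting twofold alkylation.

Step 9
Reactants: 11 bis[3-butanoyl-5-(dimethylaminomethyl)-2,4,6-trihydroxyphenyl]methane; 17 norflavaspidic acid (2.4 equiv)
Product: 18 CNP0237140.0, the linear A–CH2–B–CH2–C–CH2–D–CH2–E–CH2–F hexamer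
Conditions: 1,4-dioxane, NaOAc/AcOH buffer, 80 °C, Ar
Reagents that add atoms: none
Why: Thermal loss of dimethylamine from each aminomethylphenol unit should give an o-quinone methide that is trapped by the single free ring carbon of 17 (Mannich-base alkylation), and since 11 has no free ring carbon and 17 only one, no other C–C connectivity can form.

Compound list
1 | diethyl malonate | CCOC(=O)CC(=O)OCC | starting material
2 | formaldehyde (37% aqueous solution) | C=O | starting material
3 | diethyl methylidenemalonate | C=C(C(=O)OCC)C(=O)OCC | intermediate
4 | tetraethyl propane-1,1,3,3-tetracarboxylate | CCOC(=O)C(CC(C(=O)OCC)C(=O)OCC)C(=O)OCC | intermediate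
5 | tert-butyl acetoacetate | CC(=O)CC(=O)OC(C)(C)C | starting material
6 | methyl butyrate | CCCC(=O)OC | starting material
7 | tert-butyl 3,5-dioxooctanoate | CCCC(=O)CC(=O)CC(=O)OC(C)(C)C | intermediate
8 | di-tert-butyl 3,3'-methylenebis(5-butanoyl-2,4,6-trihydroxybenzoate) | CCCC(=O)c1c(O)c(C(=O)OC(C)(C)C)c(O)c(Cc2c(O)c(C(=O)OC(C)(C)C)c(O)c(C(=O)CCC)c2O)c1O | intermediate
9 | 3,3'-methylenebis(5-butanoyl-2,4,6-trihydroxybenzoic acid) | CCCC(=O)c1c(O)c(C(=O)O)c(O)c(Cc2c(O)c(C(=O)O)c(O)c(C(=O)CCC)c2O)c1O | intermediate
10 | bis(3-butanoyl-2,4,6-trihydroxyphenyl)methane | CCCC(=O)c1c(O)cc(O)c(Cc2c(O)cc(O)c(C(=O)CCC)c2O)c1O | intermediate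
11 | bis[3-butanoyl-5-(dimethylaminomethyl)-2,4,6-trihydroxyphenyl]methane | CCCC(=O)c1c(O)c(CN(C)C)c(O)c(Cc2c(O)c(CN(C)C)c(O)c(C(=O)CCC)c2O)c1O | intermediate
12 | phloroglucinol (benzene-1,3,5-triol) | Oc1cc(O)cc(O)c1 | starting material
13 | butanoyl chloride | CCCC(=O)Cl | starting material
14 | 1-(2,4,6-trihydroxyphenyl)butan-1-one (butyrylphloroglucinol) | CCCC(=O)c1c(O)cc(O)cc1O | intermediate
15 | 2-butanoyl-3,5-dihydroxy-4,4-dimethylcyclohexa-2,5-dien-1-one (butyrylfilicinic acid) | CCCC(=O)C1=C(O)C(C)(C)C(O)=CC1=O | intermediate
16 | 2-butanoyl-6-(dimethylaminomethyl)-3,5-dihydroxy-4,4-dimethylcyclohexa-2,5-dien-1-one | CCCC(=O)C1=C(O)C(C)(C)C(O)=C(CN(C)C)C1=O | intermediate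
17 | norflavaspidic acid, 2-butanoyl-6-[(3-butanoyl-2,4,6-trihydroxyphenyl)methyl]-3,5-dihydroxy-4,4-dimethylcyclohexa-2,5-dien-1-one | CCCC(=O)C1=C(O)C(C)(C)C(O)=C(Cc2c(O)cc(O)c(C(=O)CCC)c2O)C1=O | intermediate
18 | CNP0237140.0, hexamer of two butyrylfilicinic (rings A, F) and four butyrylphloroglucinol units (rings B–E) joined by five CH2 bridges | CCCC(=O)C1=C(O)C(C)(C)C(O)=C(Cc2c(O)c(Cc3c(O)c(Cc4c(O)c(Cc5c(O)c(CC6=C(O)C(C)(C)C(O)=C(C(=O)CCC)C6=O)c(O)c(C(=O)CCC)c5O)c(O)c(C(=O)CCC)c4O)c(O)c(C(=O)CCC)c3O)c(O)c(C(=O)CCC)c2O)C1=O | target

Total step count: 9. Longest linear sequence: 5 steps (step 1 or 2, then steps 3, 4, 5 and 9); the A–B branch (steps 6, 7, 8) joins in step 9.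

Steps most likely to fail

1. Step 3 (proposed new method). The crossed intermolecular Claisen acylation may stall because both partners rest as weakly reactive enolates. Ethoxide may also fragment 4 by retro-Michael reaction, 7 may self-condense, or annulation may stop after one malonate terminus. The fallback uses known chemistry and sets out from 14 (made in step 6). Formaldehyde 2 (0.4 equiv, 14 in excess; dilute aq. NaOH at 0 °C) hydroxymethylates one molecule of 14, and the derived quinone methide is captured by a second, which should give 10 directly. The excess of 14 keeps higher oligomers low and is recovered. The route is rejoined at 10, and steps 1–4 are bypassed. No new compound is made.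

2. Step 9. The methylene bridges already present may open by retro-Michael reaction and recombine at 80 °C in the presence of liberated amine, scrambling the order of the rings. The second alkylation may also lag so that a pentamer persists, or the quinone methide may be lost to oligomerisation. The fallback changes the order of bond formation so that the sensitive A–B and E–F bridges are made last and under milder conditions. It sets out from 11. Commercial methyl 2,4,6-trihydroxybenzoate is butanoylated with 13 (AlCl3, PhNO2) to methyl 3-butanoyl-2,4,6-trihydroxybenzoate F1, which has a single free ring carbon. Heating 11 with F1 (2.2 equiv, dioxane, 80 °C) should give the all-aromatic B–C–D–E tetramer diester F2. Saponification (aq. NaOH, 70 °C, Ar) and decarboxylation on acidification and warming give the tetramer F3, with one free carbon on each terminal ring. F3 is then alkylated with Mannich base 16 (2.2 equiv, generated from 15 as in step 8; NaOAc, MeCN, 40–50 °C), which loses amine far more readily than a phenolic Mannich base. The route is rejoined at 18.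

3. Step 8. Compound 14 may be alkylated at both free ring carbons, and the methylidene triketone may be captured by 15 that is not yet aminomethylated; both processes drain the cross-coupled dimer. The fallback replaces the twofold nucleophile by a blocked one and sets out from 15. Mannich base 16 is generated as before and trapped with methyl 3-butanoyl-2,4,6-trihydroxybenzoate F1 (prepared as in the fallback for step 9; 1.1 equiv, NaOAc, MeCN, 60 °C) to give the ester-blocked dimer F4. Saponification (aq. NaOH, 60 °C, Ar; every ring carbon stays substituted while the medium is basic) and decarboxylation on acidification and warming should give norflavaspidic acid. The route is rejoined at 17.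

Further compounds
F0 | step 3 | none | none
F1 | step 9 | methyl 3-butanoyl-2,4,6-trihydroxybenzoate | CCCC(=O)c1c(O)cc(O)c(C(=O)OC)c1O
F2 | step 9 | B–C–D–E tetramer diester: bis(3-butanoyl-2,4,6-trihydroxyphenyl)methane carrying at each free ring carbon a (3-butanoyl-2,4,6-trihydroxy-5-methoxycarbonylphenyl)methyl group | CCCC(=O)c1c(O)c(Cc3c(O)c(C(=O)OC)c(O)c(C(=O)CCC)c3O)c(O)c(Cc2c(O)c(Cc4c(O)c(C(=O)OC)c(O)c(C(=O)CCC)c4O)c(O)c(C(=O)CCC)c2O)c1O
F3 | step 9 | B–C–D–E tetramer: bis(3-butanoyl-2,4,6-trihydroxyphenyl)methane carrying at each free ring carbon a (3-butanoyl-2,4,6-trihydroxyphenyl)methyl group | CCCC(=O)c1c(O)c(Cc3c(O)cc(O)c(C(=O)CCC)c3O)c(O)c(Cc2c(O)c(Cc4c(O)cc(O)c(C(=O)CCC)c4O)c(O)c(C(=O)CCC)c2O)c1O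
F4 | step 8 | methyl 3-butanoyl-5-[(3-butanoyl-2,4-dihydroxy-5,5-dimethyl-6-oxocyclohexa-1,3-dien-1-yl)methyl]-2,4,6-trihydroxybenzoate | CCCC(=O)C1=C(O)C(C)(C)C(O)=C(Cc2c(O)c(C(=O)OC)c(O)c(C(=O)CCC)c2O)C1=O
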